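The target had to be set against the side product in epsilon, gamma and eta, three flasks that differ in their charge of starting material.

common to all: gas 75 mM (held); initiator 5 mol%
- south: starting material 0.070 M; transfer agent 0.20 M; run made earlier
- north-east: starting material 0.18 M; transfer agent 0.20 M; run made earlier
- north-west: starting material 0.50 M; transfer agent 0.20 M; run made earlier
- epsilon: starting material 0.060 M; transfer agent 0.200 M; time 5.0 min
- gamma: starting material 0.20 M; transfer agent 0.200 M; time 5.0 min
- eta: starting material 0.60 M; transfer agent 0.200 M; time 5.0 min

- south (time / min: target / %, side product / %): 0.333: 19.1, 7.5; 0.833: 25.8, 5.6; 1.50: 25.7, 6.8; 2.50: 27.0, 6.7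
- north-east (time / min: target / %, side product / %): 0.667: 28.3, 8.3; 1.33: 28.4, 8.1; 2.00: 28.6, 9.1; 2.50: 29.2, 8.2
- north-west (time / min: target / %, side product / %): 0.200: 8.9, 7.9; 0.500: 19.5, 9.2; 1.00: 26.7, 9.1; 2.50: 23.2, 9.4

(each reading ± 1 percentage point)

- share of target in all that became target or side product for epsilon, gamma, eta, in this order
- the shape of the row from first to last (falls, then rises / rises all the way / rises, then falls / hardly changes / falls all the way)

- the numbers in the tables scatter with a standard deviation of 1 percentage point
- at the start none of the gas is in solution
- "hardly changes" means that all values lie within two and a half points (for a concentration: within two and a half percent of the largest)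

1. I worked with the odds r, target per side product, the selectivity factor. Even odds, r equal to one, are the zero of the scale and mean a share of 50%. In general the share is r/(1 + r).

2. I first asked which readings had to be known well. At the last north-east reading, a shift in the target reading moves the share by 0.586 times that shift, and a shift in the side product reading moves it the other way by 2.09 times that shift, so the side product weighs more. The ratio of these two weights is r itself. From 1.33 min to 2.50 min the north-east target moved 0.8 percentage points, against a scatter of 1 point on each reading. The readings end at 2.50 min, and I carried their level on to 5.0 min.

3. Averaging the four north-east readings leaves about 1 point of uncertainty in the share from the side product readings. They give the north-east odds, target per side product, of 3.40, a share of 77.3%. The later south readings give odds of 4.11, a share of 80.4%. The last two north-west readings give 2.70, a share of 73.0%. I took these as my shares for the nearest new flasks.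

4. The forecast, made to “read the share from the plateau values”, gave 80%, 77% and 72%, with the shape "falls all the way". At eta it stood below my figure.

5. The flasks gave 79.6%, 77.4% and 70.7%, with the shape "falls all the way".

    initiator → 2 initiating radical (k = 0.0980 s⁻¹)
    starting material + initiating radical → capped initiator + first chain carrier (k = 1.40 × 10⁶ L mol⁻¹ s⁻¹)
    partner + first chain carrier → target + second chain carrier (k = 2.30 × 10⁶ L mol⁻¹ s⁻¹)
    starting material + second chain carrier → by-product + first chain carrier (k = 45000 L mol⁻¹ s⁻¹)
    transfer agent + first chain carrier → side product + idle radical (kL = 90000 L mol⁻¹ s⁻¹)
    2 idle radical → ended radicals (k = 1.00 × 10⁷ L mol⁻¹ s⁻¹)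
    2 first chain carrier → ended chains A (k = 3.00 × 10⁸ L mol⁻¹ s⁻¹)
    2 second chain carrier → ended chains B (k = 9.70 × 10⁸ L mol⁻¹ s⁻¹)
    gas ⇌ partner, rate k9*(csat - [partner]) (kL = 0.0920 s⁻¹)

In epsilon at 0.157 min, the first chain carrier went to target 5.1 times as fast as to side product. The north-east odds of 3.40, multiplied by gamma's 8.44% side product at 5.00 min, give 28.7% target, and gamma holds 29.0%. The same odds, multiplied by eta's 9.64% side product, give 32.8%, and eta holds 23.3% target at 5.00 min.

The earlier runs and the new flask are calculated with made-up constants; scatter was added.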